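## Retrosynthetic overview

Locants: C1 and C2 are the tetralin carbons carrying the side chain and the OH; C1′ is the side-chain carbinol carbon.

1. No ring is formed: the tetralin (both rings) is bought as ketone 1 and the phenol ring as enal 2, carried as its acetate 3.
2. C1–C1′ (key disconnection): direct syn-aldol between the enol 4 of ketone 1 and the C=O of 3 gives β-hydroxy ketone 5; a chiral phosphoric acid sets C1 and C1′.
3. C2–H: hydride addition to 5 through boron chelate 6 and borate 7 gives the 1,3-syn, ring-cis diol acetate 8; C2 is set by substrate control.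
4. O–acetyl: methanolysis of 8 in the same flask gives target 9.

Assumption: 1 and 2 are catalogue compounds, and TRIP is used as the enantiomer that delivers the (1R,1′S) adduct.

## Route

Step 1
Reactants: 2 (E)-3-(4-hydroxyphenyl)prop-2-enal
Product: 3 (E)-3-(4-acetoxyphenyl)prop-2-enal
Conditions: Ac2O (1.2 equiv), pyridine (1.5 equiv), DMAP (2 mol %), CH2Cl2, 0 °C to rt, 1 h
Reagents that add atoms: acetic anhydride, CC(=O)OC(C)=O
Why: Nucleophilic acyl substitution (O-acetylation) of the phenol, with no stereocentre involved; the acetate keeps the enal carbonyl electrophilic, makes the later cinnamyl alcohol less prone to ionise, and comes off in the last flask.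

Step 2
Reactants: 1 dimethoxy-2-tetralone [6,7-dimethoxy-3,4-dihydronaphthalen-2(1H)-one]; 3 (E)-3-(4-acetoxyphenyl)prop-2-enal (1.5 equiv)
Product: 5 (1R)-1-[(1S,2E)-3-(4-acetoxyphenyl)-1-hydroxyprop-2-en-1-yl]-6,7-dimethoxy-3,4-dihydronaphthalen-2(1H)-one, via enol 4 (not isolated)
Conditions: TRIP [3,3′-bis(2,4,6-triisopropylphenyl)-1,1′-binaphthyl-2,2′-diyl hydrogen phosphate] (10 mol %, antipode giving the 1R,1′S adduct), toluene (0.2 M), Ar, 0 °C, 48–72 h; cold silica plug, used at once
Reagents that add atoms: none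
Why: Proposed new method: a direct enol-mode aldol addition of a β-tetralone to an enal under chiral phosphoric acid catalysis, atom-economic with no by-product — the acid enolises 1 toward the benzylic C1 to the styrene-type enol 4 (far more populated than a cyclohexanone enol), then binds the enol O–H to P=O and the aldehyde oxygen to P–OH; this long O–H···O=P–O–H···O bridge does not pull the two oxygens into a Zimmerman–Traxler chair, so addition runs through an extended (antiperiplanar) array in which the styryl group lies over the small C1–H and away from the aryl ring and its peri C8–H, giving the syn adduct (C1 Si face of 4 onto the Re face of the C=O, the catalyst pocket choosing the enantiomeric pair) with kinetic 1,2-selectivity as for other π-nucleophiles on O-protonated enals; the closest known reaction types are phosphoric acid "enol catalysis" of α-aryl cyclic ketones (α-amination, Michael addition) and the phosphoric acid-catalysed syn-selective direct aldol of cyclohexanones with glyoxylates.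

Step 3
Reactants: 5 (1R)-1-[(1S,2E)-3-(4-acetoxyphenyl)-1-hydroxyprop-2-en-1-yl]-6,7-dimethoxy-3,4-dihydronaphthalen-2(1H)-one
Product: 9 (1S,2R)-1-[(1S,2E)-1-hydroxy-3-(4-hydroxyphenyl)prop-2-en-1-yl]-6,7-dimethoxy-1,2,3,4-tetrahydronaphthalen-2-ol, via boron chelate 6 (not isolated), via cyclic sodium borate 7 (not isolated), via diol monoacetate 8 (not isolated)
Conditions: Et2BOMe (1.1 equiv), THF/MeOH 4:1, −78 °C, 30 min; NaBH4 (1.2 equiv), −78 °C, 3 h; MeOH, rt, evaporate ×3; then K2CO3 (0.2 equiv), MeOH, 0 °C to rt; aq. NH4Cl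
Reagents that add atoms: none
Why: Narasaka–Prasad-type chelation-controlled reduction followed by Zemplén-type transesterification: Et2BOMe ties 5 up as the neutral chelate 6 (no retro-aldol, no C1 epimerisation), hydride adds to the C2 face on the side of C1–H because the other face is covered by the axial styryl and B-ethyl groups (the same face a non-chelated 1-substituted 2-tetralone offers), giving the 1,3-syn, ring-cis (2R) carbinol as borate 7, which MeOH opens to 8 before catalytic carbonate removes the aryl acetate.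

## Compound list

1 | 6,7-dimethoxy-3,4-dihydronaphthalen-2(1H)-one (6,7-dimethoxy-2-tetralone) | COc1cc2c(cc1OC)CC(=O)CC2 | starting material
2 | (E)-3-(4-hydroxyphenyl)prop-2-enal (4-hydroxycinnamaldehyde) | O=C/C=C/c1ccc(O)cc1 | starting material
3 | (E)-3-(4-acetoxyphenyl)prop-2-enal | CC(=O)Oc1ccc(/C=C/C=O)cc1 | intermediate
4 | 6,7-dimethoxy-3,4-dihydronaphthalen-2-ol (C1=C2 enol of 1; not isolated) | COc1cc2c(cc1OC)C=C(O)CC2 | intermediate
5 | (1R)-1-[(1S,2E)-3-(4-acetoxyphenyl)-1-hydroxyprop-2-en-1-yl]-6,7-dimethoxy-3,4-dihydronaphthalen-2(1H)-one (syn-aldol) | COc1cc2c(cc1OC)[C@H]([C@@H](O)/C=C/c1ccc(OC(C)=O)cc1)C(=O)CC2 | intermediate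
6 | O-diethylboryl chelate of 5: BEt2 on the C1′ oxygen, ketone oxygen datively bound to boron, (1R,1′S) as in 5 (not isolated) | COc1cc2c(cc1OC)[C@H]([C@@H](OB(CC)CC)/C=C/c1ccc(OC(C)=O)cc1)C(=O)CC2 | intermediate
7 | cyclic sodium diethylborate of 8: sodium 2,2-diethyl-1,3,2-dioxaborinan-2-uide spanning O-2 and O-1′, stereocentres as in 8 (not isolated) | [Na+].COc1cc2c(cc1OC)[C@H]([C@@H](O3)/C=C/c1ccc(OC(C)=O)cc1)[C@H](O[B-]3(CC)CC)CC2 | intermediate
8 | (1S,2R)-1-[(1S,2E)-3-(4-acetoxyphenyl)-1-hydroxyprop-2-en-1-yl]-6,7-dimethoxy-1,2,3,4-tetrahydronaphthalen-2-ol (not isolated) | COc1cc2c(cc1OC)[C@H]([C@@H](O)/C=C/c1ccc(OC(C)=O)cc1)[C@H](O)CC2 | intermediate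
9 | (1S,2R)-1-[(1S,2E)-1-hydroxy-3-(4-hydroxyphenyl)prop-2-en-1-yl]-6,7-dimethoxy-1,2,3,4-tetrahydronaphthalen-2-ol | COc1cc2c(cc1OC)[C@H]([C@@H](O)/C=C/c1ccc(O)cc1)[C@H](O)CC2 | target

## Step count

Total steps: 3. Longest linear sequence: 3 (2 → 3 → 5 → 9); from ketone 1 it is 2 steps.

## Steps most likely to fail, with fallbacks

**Step 2 (the new aldol) is the most likely to fail.** The possible failures are:
- the enal carbonyl may be too weak an electrophile for the enol;
- conjugate addition followed by hemiketal formation could compete;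
- 5 can dehydrate to the dienone;
- 5 can epimerise at C1 or revert by retro-aldol (hence cold reaction, early stop and immediate use);
- the anti isomer could form.

A within-approach adjustment is the more acidic N-triflylphosphoramide of the same scaffold, used as whichever enantiomer leads to 5.

The fallback uses known chemistry, sets out from 1 and comes back at 5. Ketone 1 is converted with TMSOTf/Et3N (CH2Cl2, 0 °C) into the conjugated enol silane [(6,7-dimethoxy-3,4-dihydronaphthalen-2-yl)oxy]trimethylsilane F1. F1 and 3 then undergo a Mukaiyama aldol addition under a tartaric-acid-derived chiral acyloxyborane (from 2-O-(2,6-diisopropoxybenzoyl)tartaric acid and BH3·THF, 20 mol %, EtCN, −78 °C). This catalyst class gives syn adducts irrespective of enol silane geometry through an open transition state and adds 1,2 to enals. The tartaric acid enantiomer is the one that delivers the (1′S) carbinol. The product, the O-trimethylsilyl aldol ether F2 (the trimethylsilyl ether of 5), is hydrolysed (1 M HCl, THF, 0 °C) to 5.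

**Step 3 is the second risk.** The tetralone ring forces the boron chelate into a half-chair with an axial styryl group, so this is not a textbook Narasaka–Prasad case and the diastereoselectivity at C2 could erode. The basic methanolysis also exposes a p-hydroxycinnamyl alcohol.

The fallback sets out from 5 and comes back at 8. Ketone 5 is silylated (Et3SiCl, imidazole, DMF, 0 °C) to (1R)-1-[(1S,2E)-3-(4-acetoxyphenyl)-1-(triethylsilyloxy)prop-2-en-1-yl]-6,7-dimethoxy-3,4-dihydronaphthalen-2(1H)-one F3, which cannot chelate. LiBH(s-Bu)3 (1.2 equiv, THF, −78 °C) then adds anti to the pseudo-axial C1 substituent, the usual steric (Felkin-type) outcome for 1-substituted 2-tetralones. This gives the cis alcohol (1S,2R)-1-[(1S,2E)-3-(4-acetoxyphenyl)-1-(triethylsilyloxy)prop-2-en-1-yl]-6,7-dimethoxy-1,2,3,4-tetrahydronaphthalen-2-ol F4. HF·pyridine (THF/pyridine, 0 °C) removes the silyl group to give 8, which is methanolysed to 9 as in the last stage of step 3.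

**Step 1 is the least risky.** Its weak point is the lability of the aryl acetate (cleavage on silica, or acyl transfer to the new hydroxyl groups in steps 2 and 3).

The fallback sets out from 2 and comes back at 9, replacing the ester by a silyl ether that is carried to the end. Aldehyde 2 is silylated (t-BuMe2SiCl, imidazole, DMF, rt) to (E)-3-[4-(tert-butyldimethylsilyloxy)phenyl]prop-2-enal F4a — written below as F5. That is, the aldehyde (E)-3-[4-(tert-butyldimethylsilyloxy)phenyl]prop-2-enal F5 is formed. The step 2 aldol of F5 with 1 (through enol 4; slower, since the enal is more electron-rich) gives (1R)-1-[(1S,2E)-3-[4-(tert-butyldimethylsilyloxy)phenyl]-1-hydroxyprop-2-en-1-yl]-6,7-dimethoxy-3,4-dihydronaphthalen-2(1H)-one F6. The step 3 reduction (Et2BOMe, NaBH4, without the carbonate stage) passes through its diethylboron chelate F7 and the corresponding cyclic sodium diethylborate F8. This gives (1S,2R)-1-[(1S,2E)-3-[4-(tert-butyldimethylsilyloxy)phenyl]-1-hydroxyprop-2-en-1-yl]-6,7-dimethoxy-1,2,3,4-tetrahydronaphthalen-2-ol F9. Bu4NF (THF, 0 °C) then gives 9.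

Further compounds
F1 | step 2 | [(6,7-dimethoxy-3,4-dihydronaphthalen-2-yl)oxy]trimethylsilane | COc1cc2c(cc1OC)C=C(O[Si](C)(C)C)CC2
F2 | step 2 | O-trimethylsilyl ether of 5, (1R)-1-[(1S,2E)-3-(4-acetoxyphenyl)-1-(trimethylsilyloxy)prop-2-en-1-yl]-6,7-dimethoxy-3,4-dihydronaphthalen-2(1H)-one | COc1cc2c(cc1OC)[C@H]([C@@H](O[Si](C)(C)C)/C=C/c1ccc(OC(C)=O)cc1)C(=O)CC2
F3 | step 3 | (1R)-1-[(1S,2E)-3-(4-acetoxyphenyl)-1-(triethylsilyloxy)prop-2-en-1-yl]-6,7-dimethoxy-3,4-dihydronaphthalen-2(1H)-one | COc1cc2c(cc1OC)[C@H]([C@@H](O[Si](CC)(CC)CC)/C=C/c1ccc(OC(C)=O)cc1)C(=O)CC2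
F4 | step 3 | (1S,2R)-1-[(1S,2E)-3-(4-acetoxyphenyl)-1-(triethylsilyloxy)prop-2-en-1-yl]-6,7-dimethoxy-1,2,3,4-tetrahydronaphthalen-2-ol | COc1cc2c(cc1OC)[C@H]([C@@H](O[Si](CC)(CC)CC)/C=C/c1ccc(OC(C)=O)cc1)[C@H](O)CC2
F5 | step 1 | (E)-3-[4-(tert-butyldimethylsilyloxy)phenyl]prop-2-enal | CC(C)(C)[Si](C)(C)Oc1ccc(/C=C/C=O)cc1
F6 | step 1 | (1R)-1-[(1S,2E)-3-[4-(tert-butyldimethylsilyloxy)phenyl]-1-hydroxyprop-2-en-1-yl]-6,7-dimethoxy-3,4-dihydronaphthalen-2(1H)-one | COc1cc2c(cc1OC)[C@H]([C@@H](O)/C=C/c1ccc(O[Si](C)(C)C(C)(C)C)cc1)C(=O)CC2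
F7 | step 1 | O-diethylboryl chelate of F6 (BEt2 on the C1′ oxygen, ketone oxygen bound to boron) | COc1cc2c(cc1OC)[C@H]([C@@H](OB(CC)CC)/C=C/c1ccc(O[Si](C)(C)C(C)(C)C)cc1)C(=O)CC2
F8 | step 1 | cyclic sodium diethylborate of F9 (2,2-diethyl-1,3,2-dioxaborinan-2-uide spanning O-2 and O-1′) | [Na+].COc1cc2c(cc1OC)[C@H]([C@@H](O3)/C=C/c1ccc(O[Si](C)(C)C(C)(C)C)cc1)[C@H](O[B-]3(CC)CC)CC2
F9 | step 1 | (1S,2R)-1-[(1S,2E)-3-[4-(tert-butyldimethylsilyloxy)phenyl]-1-hydroxyprop-2-en-1-yl]-6,7-dimethoxy-1,2,3,4-tetrahydronaphthalen-2-ol | COc1cc2c(cc1OC)[C@H]([C@@H](O)/C=C/c1ccc(O[Si](C)(C)C(C)(C)C)cc1)[C@H](O)CC2
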